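## Structural features

Cinnamtannin A2 (21) is a linear tetramer of (−)-epicatechin. Each unit is a 2-aryl-chroman-3-ol: a phloroglucinol-type ring A fused to a pyran ring C that carries a catechol ring B at C2. The units are numbered 1 (top, C8 unsubstituted) to 4 (terminal, C4 a methylene group); three interflavan bonds join C4 of one unit to C8 of the next, each 4β, that is trans to the neighbouring C3 oxygen. There are eleven stereocentres: the contiguous triads C2/C3/C4 of units 1 to 3 (2,3-cis, 3,4-trans) and the pair C2/C3 of unit 4, every unit being 2R,3R. The fragile elements are the sixteen phenols and the three doubly benzylic interflavan bonds. Catechols oxidise in air, free phenols allow base-induced opening of ring C with epimerisation at C2, and the interflavan bonds ionise under acid, so the last steps must be neutral. The real difficulty is control of chain length, of C8 against C6 attachment on each ring A, and of the cis,trans triad in the extended units. In unit 1 the ring oxygen O1 and the benzhydryl carbon C4 (bonded to C4a of its own ring A and to C8 of unit 2) are ortho on ring A. O1–C8a–C4a–C4 is therefore the heterodiene of an ortho-quinone methide and C2–C3 the alkene of a cis-β-oxygenated styrene, so ring C of unit 1 is a [4+2] adduct; this is what the key step uses.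

## Logic of the disconnections

21 to 20: the nineteen benzylic O–CH2 bonds are cut last. Benzyl is the only protecting group on oxygen, so one neutral hydrogenolysis releases all phenols and the three secondary alcohols of units 2 to 4 at once. The forward step must leave the interflavan C–C bonds and the O1–C2 ethers intact.

20 to 19: the acyl–oxygen bond at O3 of unit 1 is cut. The ester is what the 2π partner brings into the cycloaddition. Its removal by hydride rather than by hydroxide or acid keeps base away from the C2 centres and acid away from the interflavan bonds.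

19 to 13 and 17, through 18: C3–C4 and O1–C2 of unit 1 are cut. This removes ring C of unit 1 with its three stereocentres in one operation. It also turns the top interflavan bond into an ordinary aryl–carbinol bond, whose attachment to C8 of unit 2 is fixed by construction. 13 needs no control at the carbinol carbon, since both epimers lose water to the same 18, and 17 is achiral. The forward step must be regioselective, exo, face-selective and run under acid mild enough to spare three interflavan bonds. Only unit 1 is built this way: repeating the annulation for units 2 and 3 would need position-selective bromination of oligomers and three runs of an untested step, whereas units 2 to 4 are available intact from 1.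

13 to 7 and 10, through 11 and 12: the bond between the carbinol carbon and C8 of unit 2 is cut. The large fragment is made the nucleophile because 7 already carries bromine at that carbon; the small fragment is the aldehyde because its substitution pattern is fixed in 9. The opposite polarity would need directed lithiation of a phenol ether with two competing doubly activated positions. The phenol is masked as a silyl ether removed by fluoride. An acetal would need acid for its removal, and the same acid would ionise the carbinol. The forward step needs halogen–lithium exchange to outrun benzylic deprotonation and a work-up free of acid.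

10 to 9 to 8: the O–Si bond and two O–benzyl bonds are cut. The hydroxyl next to the formyl group is hydrogen-bonded and is the last to react, which differentiates the three oxygens without a separate regiochemical operation.

7 to 6 and 5: the bond C4 (unit 2)–C8 (unit 3) is cut. A flavan-4-yl cation adds to C8 of a benzylated ring A anti to the C3 substituent. The bromine on 5 blocks self-condensation of the electrophile and is the later handle for lithiation, so it does double duty. The forward step must prefer C8 of the upper unit of 6 over the C6 positions and run cold enough that the bond already present in 6 does not ionise.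

6 to 4 and 3: the bond C4 (unit 3)–C8 (unit 4) is cut in the same way. Here the electrophile is uncapped, so the nucleophile 3 is used in excess and recovered.

5 to 4 to 3 to 2 to 1: the C8–Br bond, the C4–O bond and the benzyl ethers are cut back to the chiral pool compound 1. 1 supplies C2 and C3 of units 2, 3 and 4 (six stereocentres); steps 5 and 6 set C4 of units 3 and 2; step 12 sets the remaining three.

17 to 15 and 16, then 15 to 14: the enol ester C–O bond is cut to a terminal alkyne and the acid, then one carbon is cut from the alkyne. The forward addition must be anti-Markovnikov and Z-selective, because the Z geometry is what later gives the 2,3-cis relation.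

## Other disconnections considered

Alternative 1: The cut runs through ring A of unit 2, at C8–C8a and C6–C7. In the forward sense the 4β-(silyloxyethynyl)flavan A1 (unit 1 complete) would be heated with the 3-benzyloxy-4-cinnamylcyclobutenone A2. Electrocyclic opening to a vinylketene, [2+2] addition to the ynol ether, a second opening and a 6π closure would give the phenol A3. In A3 unit 1 sits at C8 of a new ring A whose oxygens are differentiated (free at C8a, silylated at C7, benzylated at C5) and whose C4a carries a (Z)-cinnamyl chain.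
- In its favour: the 4→8 connectivity follows from the atom order of the cascade and cannot leak to C6. The conditions are neutral, so no interflavan bond is at risk. The benzannulation is a well-established reaction class.
- On these three points it is the equal or the better of the chosen plan, whose steps 5 and 6 rely on the inherent C8 preference of ring A and whose step 12 uses acid and an untested 2π partner.
- Against it: the key step creates no stereocentre. Ring C of unit 2 must still be closed from the Z-alkene with control of C2 and C3; asymmetric dihydroxylation of cis-alkenes is usually poorly face-selective, and the etherification that follows must be stereospecific. C4 of unit 2 is then still a methylene group, so units 3 and 4 would be attached afterwards by the same oxidation and cationic coupling as in steps 3 and 6. A1 itself needs a silyl ynol ether at a hindered benzylic carbon.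
- Comparison: it solves one interflavan bond cleanly but leaves most of the molecule to conventional chemistry. The step count would be clearly above the fourteen of the chosen route.

Alternative 2: The cut is C4a–C8a of ring A of unit 4. The 3,5,7-trioxooctanoate A4, carrying the benzyl-protected units 1 to 3 at its C2, would be folded by base, C6 attacking the ester carbon, to the 3-substituted 2,4,6-trihydroxyacetophenone A5.
- In its favour: the folding is biomimetic and runs under mild base, where interflavan bonds are safe (better than the acid of step 12). The attachment to ring A is fixed by the position of the substituent on the chain. The acetyl group is a handle for chalcone chemistry. As a single bond-forming event a Claisen condensation is mechanistically simpler and more predictable than step 12.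
- Against it: poly-β-carbonyl chains can also close by aldol reaction or by lactonisation to pyranones. The carbon of A4 that must bear the bulky flavanyl group is the least nucleophilic position of a polyketide polyanion, so making A4 is a problem in itself.
- After the key step ring C of unit 4 and both of its stereocentres are still missing. Either of the two hydroxyls ortho to the acetyl group of A5 could close the pyran, so the 8-linked against 6-linked question returns. The C4 carbonyl must then be removed and the cis 3-hydroxyl installed with absolute control.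
- Comparison: the chosen plan takes unit 4 intact from 1, with both stereocentres. The alternative would spend many steps rebuilding what the chiral pool supplies, and its step economy is distinctly worse.

Alternative 3: The cut is C2=C3 of ring C of unit 1 at the flav-2-ene oxidation level. A6 is the 3,4-bis(benzyloxy)benzoate of the ring A phenol, with a benzylic carbon bearing a vinyl group and C8 of unit 2. It would be treated with the reagent made from TiCl4, Zn, PbCl2, TMEDA and CH3CHBr2. A titanium alkylidene would engage the terminal alkene and the ester carbonyl and close the 4-aryl-flav-2-ene A7.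
- In its favour: it closes the same ring as the chosen key step, but without acid. C4 is set beforehand and is not touched. Carbonyl–olefin ring closure of olefinic esters with reduced titanium alkylidenes is established chemistry, so the precedent is better than for step 12. Ring B enters by a simple acylation.
- Against it: A6 needs the doubly benzylic, vinyl-bearing stereocentre to be set on the trimer beforehand. That is the same facial problem as in step 12, without the organisation of a ring-forming transition state. The ester of a di-ortho-substituted phenol is hindered.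
- After the key step C2 and C3 remain open. Hydroboration–oxidation of the enol ether anti to the C4 aryl group would place the 3-hydroxyl correctly trans to C4. It would, however, deliver hydrogen to C2 on the same face, leaving ring B trans to the hydroxyl (the catechin-type arrangement). That cannot be corrected by a simple oxidation–reduction at C3.
- Comparison: equal in the ring formed, better in mildness and precedent for the step itself. It is worse in that the three stereocentres are spread over three operations, and the endgame would be several steps longer with the C2 configuration unresolved.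

Key step: step 12

Remarks on the chemistry (assumptions):
- The structures of 13, 17 and 19 were checked atom by atom against 21 (ring A substitution, 4β→8 links, 2,3-cis/3,4-trans triads). No correction was needed.
- 2,4,6-Trihydroxybenzaldehyde (8), 3,4-bis(benzyloxy)benzaldehyde (14) and pivalic acid (16) are taken as purchasable.
- 4 and 5 are drawn as the 4β ethers expected from attack anti to the 3-benzyloxy group. The C4 epimer would serve equally, because this centre is ionised in steps 5 and 6.
- Which enantiomer of the phosphoric acid is matched with the chiral oligomer in step 12 cannot be derived from first principles. The step uses whichever enantiomer delivers the drawn configuration of 19.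
- Step 12 is a condensation: the carbinol hydroxyl and the phenolic hydrogen of 13 leave as one molecule of water, which the molecular sieves bind.

## Route

Step 1
Reactants: 1 (−)-epicatechin
Product: 2 5,7,3′,4′-tetra-O-benzyl-(−)-epicatechin
Conditions: BnBr (4.4 equiv), K2CO3, DMF, 0 °C → rt
Reagents that add atoms: benzyl bromide, BrCc1ccccc1
Why: Williamson etherification of the four phenols with a weak base; the aliphatic 3-hydroxyl is not deprotonated and C2/C3 are untouched.

Step 2
Reactants: 2 5,7,3′,4′-tetra-O-benzyl-(−)-epicatechin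
Product: 3 3,5,7,3′,4′-penta-O-benzyl-(−)-epicatechin
Conditions: NaH, BnBr, Bu4NI (cat.), DMF, 0 °C → rt
Reagents that add atoms: benzyl bromide, BrCc1ccccc1
Why: Williamson etherification of the secondary alkoxide; with all phenols capped, the base-induced opening of ring C that epimerises C2 is not available.

Step 3
Reactants: 3 3,5,7,3′,4′-penta-O-benzyl-(−)-epicatechin
Product: 4 4β-(2-ethoxyethoxy)-3,5,7,3′,4′-penta-O-benzylepicatechin
Conditions: DDQ (2 equiv), 2-ethoxyethanol (6 equiv), CH2Cl2, rt
Reagents that add atoms: 2-ethoxyethanol, CCOCCO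
Why: Oxidative benzylic etherification: DDQ abstracts hydride from C4, which is activated by the 5,7-dioxygenated ring A, and the alcohol captures the flavan-4-yl cation anti to the 3-benzyloxy group.

Step 4
Reactants: 4 4β-(2-ethoxyethoxy)-3,5,7,3′,4′-penta-O-benzylepicatechin
Product: 5 8-bromo-4β-(2-ethoxyethoxy)-3,5,7,3′,4′-penta-O-benzylepicatechin
Conditions: NBS (1.05 equiv), CH2Cl2, −40 → 0 °C
Reagents that add atoms: N-bromosuccinimide, O=C1CCC(=O)N1Br
Why: Electrophilic aromatic bromination; in benzylated flavan-3-ols C8 (between O1 and the 7-benzyloxy group) reacts before C6, which lies between two benzyloxy groups.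

Step 5
Reactants: 4 4β-(2-ethoxyethoxy)-3,5,7,3′,4′-penta-O-benzylepicatechin; 3 3,5,7,3′,4′-penta-O-benzyl-(−)-epicatechin (4 equiv, excess recovered)
Product: 6 perbenzylated dimer, [penta-O-benzylepicatechin]-(4β→8)-[penta-O-benzylepicatechin] (units 3 and 4)
Conditions: TMSOTf (0.1 equiv), CH2Cl2, −78 °C; Et3N quench
Reagents that add atoms: none
Why: Lewis-acid ionisation of the C4 ether gives the flavan-4-yl cation, which C8 of 3 attacks in a Friedel–Crafts-type flavan coupling anti to the 3-benzyloxy group, setting C4 of unit 3 as 4β; the excess of 3 suppresses further chain growth.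

Step 6
Reactants: 6 perbenzylated dimer (1.2 equiv); 5 8-bromo-4β-(2-ethoxyethoxy)-3,5,7,3′,4′-penta-O-benzylepicatechin
Product: 7 8-bromo perbenzylated trimer, 8-bromo-[penta-O-benzylepicatechin]-(4β→8)-[penta-O-benzylepicatechin]-(4β→8)-[penta-O-benzylepicatechin] (units 2 to 4)
Conditions: TMSOTf (0.3 equiv), CH2Cl2, −78 → −40 °C; Et3N quench
Reagents that add atoms: none
Why: The same cationic flavan coupling; the bromine on 5 prevents self-condensation and growth at the top end, C8 of the upper unit of 6 is its most nucleophilic position, and attack anti to the 3-benzyloxy group sets C4 of unit 2 as 4β.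

Step 7
Reactants: 8 2,4,6-trihydroxybenzaldehyde
Product: 9 2-hydroxy-4,6-bis(benzyloxy)benzaldehyde
Conditions: BnBr (2.05 equiv), K2CO3 (2.2 equiv), DMF, 0 °C → rt
Reagents that add atoms: benzyl bromide, BrCc1ccccc1
Why: Williamson etherification under stoichiometric control; the para hydroxyl and one ortho hydroxyl react, while the second ortho hydroxyl is held in a hydrogen bond to the formyl group and is the least nucleophilic.

Step 8
Reactants: 9 2-hydroxy-4,6-bis(benzyloxy)benzaldehyde
Product: 10 2-(tert-butyldimethylsilyloxy)-4,6-bis(benzyloxy)benzaldehyde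
Conditions: TBSCl, imidazole, DMF, rt
Reagents that add atoms: tert-butyldimethylsilyl chloride, CC(C)(C)[Si](C)(C)Cl
Why: Silylation of the remaining phenol; a fluoride-labile group is chosen because an acid-labile one could not be removed later without ionising the carbinol.

Step 9
Reactants: 7 8-bromo perbenzylated trimer; 10 2-(tert-butyldimethylsilyloxy)-4,6-bis(benzyloxy)benzaldehyde (1.5 equiv)
Product: 13 (2-hydroxy-4,6-bis(benzyloxy)phenyl)(perbenzylated trimer-8-yl)methanol as a mixture of carbinol epimers, via trimer-8-yllithium 11 (not isolated), via O-silyl carbinol lithium alkoxide 12 (not isolated)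
Conditions: t-BuLi (2.1 equiv), THF, −78 °C; 10, −78 °C; TBAF (3 equiv), −78 → 0 °C; aq. NH4Cl; chromatography on Et3N-deactivated silica
Reagents that add atoms: none
Why: Bromine–lithium exchange at −78 °C outruns benzylic deprotonation, and 11 adds to the non-enolisable aldehyde (1,2-addition of an aryllithium). Fluoride then removes the silyl group from whichever oxygen holds it, so the carbinol never meets acid; both epimers converge in step 12.

Step 10
Reactants: 14 3,4-bis(benzyloxy)benzaldehyde
Product: 15 4-ethynyl-1,2-bis(benzyloxy)benzene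
Conditions: dimethyl (1-diazo-2-oxopropyl)phosphonate (1.3 equiv), K2CO3, MeOH/THF, 0 °C → rt
Reagents that add atoms: dimethyl (1-diazo-2-oxopropyl)phosphonate, CC(=O)C(=[N+]=[N-])P(=O)(OC)OC
Why: Seyferth–Gilbert homologation with the Ohira–Bestmann reagent: the diazomethylphosphonate anion formed in situ olefinates the aldehyde, and loss of N2 with 1,2-hydrogen shift gives the terminal alkyne.

Step 11
Reactants: 15 4-ethynyl-1,2-bis(benzyloxy)benzene; 16 pivalic acid
Product: 17 (Z)-2-[3,4-bis(benzyloxy)phenyl]ethenyl pivalate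
Conditions: [RuCl2(p-cymene)]2 (1 mol%), P(4-ClC6H4)3 (3 mol%), DMAP (4 mol%), toluene, 60 °C
Reagents that add atoms: none
Why: Ruthenium-catalysed anti-Markovnikov hydro-oxycarbonylation of a terminal alkyne; carboxylate attack on the ruthenium vinylidene carbon followed by protonolysis gives the (Z)-enol ester.

Step 12
Reactants: 13 (2-hydroxy-4,6-bis(benzyloxy)phenyl)(perbenzylated trimer-8-yl)methanol; 17 (Z)-2-[3,4-bis(benzyloxy)phenyl]ethenyl pivalate (3 equiv)
Product: 19 perbenzylated cinnamtannin A2 3-O-pivalate of unit 1, via (E)-ortho-quinone methide 18 (not isolated)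
Conditions: TRIP [3,3′-bis(2,4,6-triisopropylphenyl)-1,1′-binaphthyl-2,2′-diyl hydrogen phosphate] (10 mol%; the antipode that furnishes 4R in unit 1), 5 Å molecular sieves (bind the water released), CH2Cl2, −20 °C → rt, slow addition of 13
Reagents that add atoms: none
Why: Proposed new method: the phosphoric acid ionises either epimer of 13 (a carbinol flanked by two trioxygenated rings) with loss of one molecule of water to the hydrogen-bonded ortho-quinone methide 18, and 17 adds across O1=C8a–C4a=C4 in an asynchronous inverse-demand hetero-Diels–Alder reaction in which the pivaloyloxy-bearing carbon bonds to C4 while charge builds at the benzylic carbon para to a benzyloxy group, which the quinone oxygen then captures. The closest known reaction type is the Brønsted-acid-catalysed [4+2] addition of ortho-quinone methides from ortho-hydroxybenzhydrols to electron-rich styrenes giving 2,4-diarylchromans, whereas a (Z)-β-acyloxystyrene as 2π partner and the exo sense are untested. Ring C of unit 1 closes as a six-membered pyran by [4+2] cycloaddition, forming C3–C4 and O1–C2 (in the stepwise limit a 6-endo capture of the benzylic cation by the ring A oxygen). Regiochemistry follows from the styrene polarisation, because the 4-benzyloxyphenyl group is a much stronger donor than the acyloxy group. C2 and C3 come out cis because addition to the Z-alkene is suprafacial. C3 and C4 come out trans when ring B and the pivalate point away from the diene (exo), which keeps the pivalate over the open hydrogen-bearing side of C4 and away from the 5-benzyloxy group of ring A and the ortho oxygens of the twisted aryl group at C4. The absolute configuration at C4, and with it at C2 and C3, is set by the face of 18 left open by the bound chiral phosphate, reinforced or opposed by the stereocentres of unit 2. The step also needs chemoselectivity over capture of 18 by free C6 positions of other molecules, which the excess of 17 and the low stationary concentration of 18 should provide.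

Step 13
Reactants: 19 perbenzylated cinnamtannin A2 3-O-pivalate of unit 1
Product: 20 nonadeca-O-benzyl cinnamtannin A2 (3-hydroxyl of unit 1 free)
Conditions: LiAlH4 (3 equiv), THF, 0 °C → rt
Reagents that add atoms: none
Why: Reductive cleavage of the hindered ester by hydride at the acyl carbon; benzyl ethers and interflavan bonds are inert, and no stereocentre is touched because the C3–O bond stays intact.

Step 14
Reactants: 20 nonadeca-O-benzyl cinnamtannin A2
Product: 21 cinnamtannin A2
Conditions: H2 (1 atm), Pd(OH)2 on carbon, THF/MeOH/H2O, rt; filtration, lyophilisation under argon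
Reagents that add atoms: none
Why: Catalytic hydrogenolysis of all nineteen benzyl ethers under neutral conditions; the interflavan C–C bonds and the O1–C2 ring ethers are not cleaved under the conditions routinely used to debenzylate flavan-3-ols.

## Compound list

1 | (−)-epicatechin | Oc1cc(O)c2c(c1)O[C@H](c1ccc(O)c(O)c1)[C@H](O)C2 | starting material
2 | 5,7,3′,4′-tetra-O-benzyl-(−)-epicatechin | c3ccccc3COc1cc(OCc3ccccc3)c2c(c1)O[C@H](c1ccc(OCc3ccccc3)c(OCc3ccccc3)c1)[C@H](O)C2 | intermediate
3 | 3,5,7,3′,4′-penta-O-benzyl-(−)-epicatechin | c3ccccc3COc1cc(OCc3ccccc3)c2c(c1)O[C@H](c1ccc(OCc3ccccc3)c(OCc3ccccc3)c1)[C@H](OCc3ccccc3)C2 | intermediate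
4 | 4β-(2-ethoxyethoxy)-3,5,7,3′,4′-penta-O-benzylepicatechin | c3ccccc3COc1cc(OCc3ccccc3)c2c(c1)O[C@H](c1ccc(OCc3ccccc3)c(OCc3ccccc3)c1)[C@H](OCc3ccccc3)[C@H]2OCCOCC | intermediate
5 | 8-bromo-4β-(2-ethoxyethoxy)-3,5,7,3′,4′-penta-O-benzylepicatechin | Brc1c(OCc3ccccc3)cc(OCc3ccccc3)c2c1O[C@H](c1ccc(OCc3ccccc3)c(OCc3ccccc3)c1)[C@H](OCc3ccccc3)[C@H]2OCCOCC | intermediate
6 | perbenzylated dimer, [penta-O-benzylepicatechin]-(4β→8)-[penta-O-benzylepicatechin] | c3ccccc3COc1cc(OCc3ccccc3)c2c(c1)O[C@H](c1ccc(OCc3ccccc3)c(OCc3ccccc3)c1)[C@H](OCc3ccccc3)[C@H]2c1c(OCc3ccccc3)cc(OCc3ccccc3)c2c1O[C@H](c1ccc(OCc3ccccc3)c(OCc3ccccc3)c1)[C@H](OCc3ccccc3)C2 | intermediate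
7 | 8-bromo perbenzylated trimer (units 2 to 4, all links 4β→8) | Brc1c(OCc3ccccc3)cc(OCc3ccccc3)c2c1O[C@H](c1ccc(OCc3ccccc3)c(OCc3ccccc3)c1)[C@H](OCc3ccccc3)[C@H]2c1c(OCc3ccccc3)cc(OCc3ccccc3)c2c1O[C@H](c1ccc(OCc3ccccc3)c(OCc3ccccc3)c1)[C@H](OCc3ccccc3)[C@H]2c1c(OCc3ccccc3)cc(OCc3ccccc3)c2c1O[C@H](c1ccc(OCc3ccccc3)c(OCc3ccccc3)c1)[C@H](OCc3ccccc3)C2 | intermediate
8 | 2,4,6-trihydroxybenzaldehyde | O=Cc1c(O)cc(O)cc1O | starting material
9 | 2-hydroxy-4,6-bis(benzyloxy)benzaldehyde | O=Cc1c(O)cc(OCc2ccccc2)cc1OCc1ccccc1 | intermediate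
10 | 2-(tert-butyldimethylsilyloxy)-4,6-bis(benzyloxy)benzaldehyde | O=Cc1c(O[Si](C)(C)C(C)(C)C)cc(OCc2ccccc2)cc1OCc1ccccc1 | intermediate
11 | perbenzylated trimer-8-yllithium | [Li]c1c(OCc3ccccc3)cc(OCc3ccccc3)c2c1O[C@H](c1ccc(OCc3ccccc3)c(OCc3ccccc3)c1)[C@H](OCc3ccccc3)[C@H]2c1c(OCc3ccccc3)cc(OCc3ccccc3)c2c1O[C@H](c1ccc(OCc3ccccc3)c(OCc3ccccc3)c1)[C@H](OCc3ccccc3)[C@H]2c1c(OCc3ccccc3)cc(OCc3ccccc3)c2c1O[C@H](c1ccc(OCc3ccccc3)c(OCc3ccccc3)c1)[C@H](OCc3ccccc3)C2 | intermediate (not isolated)
12 | lithium alkoxide of [2-(tert-butyldimethylsilyloxy)-4,6-bis(benzyloxy)phenyl](perbenzylated trimer-8-yl)methanol, either carbinol epimer | CC(C)(C)[Si](C)(C)Oc1cc(OCc3ccccc3)cc(OCc3ccccc3)c1C(O[Li])c1c(OCc3ccccc3)cc(OCc3ccccc3)c2c1O[C@H](c1ccc(OCc3ccccc3)c(OCc3ccccc3)c1)[C@H](OCc3ccccc3)[C@H]2c1c(OCc3ccccc3)cc(OCc3ccccc3)c2c1O[C@H](c1ccc(OCc3ccccc3)c(OCc3ccccc3)c1)[C@H](OCc3ccccc3)[C@H]2c1c(OCc3ccccc3)cc(OCc3ccccc3)c2c1O[C@H](c1ccc(OCc3ccccc3)c(OCc3ccccc3)c1)[C@H](OCc3ccccc3)C2 | intermediate (not isolated)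
13 | (2-hydroxy-4,6-bis(benzyloxy)phenyl)(perbenzylated trimer-8-yl)methanol, either carbinol epimer | Oc1cc(OCc3ccccc3)cc(OCc3ccccc3)c1C(O)c1c(OCc3ccccc3)cc(OCc3ccccc3)c2c1O[C@H](c1ccc(OCc3ccccc3)c(OCc3ccccc3)c1)[C@H](OCc3ccccc3)[C@H]2c1c(OCc3ccccc3)cc(OCc3ccccc3)c2c1O[C@H](c1ccc(OCc3ccccc3)c(OCc3ccccc3)c1)[C@H](OCc3ccccc3)[C@H]2c1c(OCc3ccccc3)cc(OCc3ccccc3)c2c1O[C@H](c1ccc(OCc3ccccc3)c(OCc3ccccc3)c1)[C@H](OCc3ccccc3)C2 | intermediate
14 | 3,4-bis(benzyloxy)benzaldehyde | O=Cc1ccc(OCc2ccccc2)c(OCc2ccccc2)c1 | starting material
15 | 4-ethynyl-1,2-bis(benzyloxy)benzene | C#Cc1ccc(OCc2ccccc2)c(OCc2ccccc2)c1 | intermediate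
16 | pivalic acid | CC(C)(C)C(=O)O | starting material
17 | (Z)-2-[3,4-bis(benzyloxy)phenyl]ethenyl pivalate | CC(C)(C)C(=O)O/C=C\c1ccc(OCc3ccccc3)c(OCc3ccccc3)c1 | intermediate
18 | (E)-ortho-quinone methide, 3,5-bis(benzyloxy)-6-[(perbenzylated trimer-8-yl)methylidene]cyclohexa-2,4-dien-1-one | O=C1C=C(OCc3ccccc3)C=C(OCc3ccccc3)/C1=C\c1c(OCc3ccccc3)cc(OCc3ccccc3)c2c1O[C@H](c1ccc(OCc3ccccc3)c(OCc3ccccc3)c1)[C@H](OCc3ccccc3)[C@H]2c1c(OCc3ccccc3)cc(OCc3ccccc3)c2c1O[C@H](c1ccc(OCc3ccccc3)c(OCc3ccccc3)c1)[C@H](OCc3ccccc3)[C@H]2c1c(OCc3ccccc3)cc(OCc3ccccc3)c2c1O[C@H](c1ccc(OCc3ccccc3)c(OCc3ccccc3)c1)[C@H](OCc3ccccc3)C2 | intermediate (not isolated)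
19 | perbenzylated cinnamtannin A2 3-O-pivalate of unit 1 | c3ccccc3COc1cc(OCc3ccccc3)c2c(c1)O[C@H](c1ccc(OCc3ccccc3)c(OCc3ccccc3)c1)[C@H](OC(=O)C(C)(C)C)[C@H]2c1c(OCc3ccccc3)cc(OCc3ccccc3)c2c1O[C@H](c1ccc(OCc3ccccc3)c(OCc3ccccc3)c1)[C@H](OCc3ccccc3)[C@H]2c1c(OCc3ccccc3)cc(OCc3ccccc3)c2c1O[C@H](c1ccc(OCc3ccccc3)c(OCc3ccccc3)c1)[C@H](OCc3ccccc3)[C@H]2c1c(OCc3ccccc3)cc(OCc3ccccc3)c2c1O[C@H](c1ccc(OCc3ccccc3)c(OCc3ccccc3)c1)[C@H](OCc3ccccc3)C2 | intermediate
20 | nonadeca-O-benzyl cinnamtannin A2 (3-hydroxyl of unit 1 free) | c3ccccc3COc1cc(OCc3ccccc3)c2c(c1)O[C@H](c1ccc(OCc3ccccc3)c(OCc3ccccc3)c1)[C@H](O)[C@H]2c1c(OCc3ccccc3)cc(OCc3ccccc3)c2c1O[C@H](c1ccc(OCc3ccccc3)c(OCc3ccccc3)c1)[C@H](OCc3ccccc3)[C@H]2c1c(OCc3ccccc3)cc(OCc3ccccc3)c2c1O[C@H](c1ccc(OCc3ccccc3)c(OCc3ccccc3)c1)[C@H](OCc3ccccc3)[C@H]2c1c(OCc3ccccc3)cc(OCc3ccccc3)c2c1O[C@H](c1ccc(OCc3ccccc3)c(OCc3ccccc3)c1)[C@H](OCc3ccccc3)C2 | intermediate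
21 | cinnamtannin A2 | Oc1cc(O)c2c(c1)O[C@H](c1ccc(O)c(O)c1)[C@H](O)[C@H]2c1c(O)cc(O)c2c1O[C@H](c1ccc(O)c(O)c1)[C@H](O)[C@H]2c1c(O)cc(O)c2c1O[C@H](c1ccc(O)c(O)c1)[C@H](O)[C@H]2c1c(O)cc(O)c2c1O[C@H](c1ccc(O)c(O)c1)[C@H](O)C2 | target

## Step count and risk

Total: 14 steps. Longest linear sequence: 9 steps (steps 1, 2, 3, 4, 6, 9, 12, 13, 14 from 1).

Step 12 (key step, proposed new method). Three things may go wrong.
- Bond formation at C4 may be slow. The methide carbon of 18 lies between two di-ortho-oxygenated rings, so it is both strongly stabilised and shielded. 18 could then be consumed by self-condensation with free C6 positions, or simply return to 13 by re-addition of water if the sieves do not bind it.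
- The addition may run endo, or stepwise through a free benzylic cation with loss of the alkene geometry. Either would erode the 3,4-trans or the 2,3-cis relation.
- The bulky phosphate may fail to override the intrinsic facial bias of the chiral oligomer.

The fallback uses only the established cationic flavan coupling; it sets out from 7 and 5 and returns at 21. Bromine–lithium exchange on 7 (t-BuLi, THF, −78 °C) and a methanol quench would give the perbenzylated trimer with free C8, F1. F1 would be coupled with the bromo-capped electrophile 5 (TMSOTf, CH2Cl2, −78 °C; near-equimolar amounts, since the cap excludes self-condensation) to the 8-bromo perbenzylated tetramer F2, with unit 1 attached 4β by attack anti to its 3-benzyloxy group. Hydrogenolysis of F2 over Pd(OH)2 on carbon with one equivalent of Et3N would remove the bromine and all twenty benzyl groups and give 21.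

Step 9. The hindered aryllithium 11 may be protonated or may attack silicon faster than it adds to the electron-rich, di-ortho-substituted aldehyde. Benzylic lithiation may also compete with the exchange. The product may ionise during purification. The fallback reverses the polarity so that the cheap partner can be used in excess; it sets out from 7 and returns at 13. Lithium species 11 would be quenched with DMF, a small electrophile, to give the perbenzylated trimer-8-carbaldehyde F3. Purchasable 3,5-bis(benzyloxy)phenol would be converted (NaH, Et2NCOCl, THF) into 3,5-bis(benzyloxy)phenyl N,N-diethylcarbamate F4. F4 would be lithiated between the carbamate and a benzyloxy group (s-BuLi, TMEDA, THF, −78 °C; the carbamate is the strongest ortho director present) and added in excess to F3 at −78 °C with a cold quench, giving the carbinol carbamate F5. LiAlH4 in THF would cleave the aryl carbamate without acid and give 13; a carbamoyl group that had migrated to the benzylic oxygen would be removed in the same way.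

Step 6. Attack may occur at a C6 position of 6 instead of C8 of its upper unit. The less reactive bromo-capped electrophile may also need activation strong enough to ionise the interflavan bond already present, scrambling the chain. The fallback uses orthogonal activation so that each coupling has a monomer as nucleophile; it sets out from 4, 5 and 3 and returns at 7. 4 would be converted with 2,6-dimethylbenzenethiol and BF3·OEt2 (CH2Cl2, −78 °C) into 4β-(2,6-dimethylphenylthio)-penta-O-benzylepicatechin F6. 5 would be coupled with F6 under BF3·OEt2 at −78 °C, which activates the alkoxy group but leaves the sulfide alone, to give the 8-bromo perbenzylated dimer 4β-thioether F7. F7 would then be activated thiophilically (I2, Ag2O, CH2Cl2, −40 °C) in the presence of 3 to give 7.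

Step 7. Alkylation may not stop cleanly at the dibenzyl stage, and C-benzylation of the phloroglucinol ring may compete. The fallback over-alkylates and then removes one group selectively; it sets out from 8 and returns at 9. Exhaustive benzylation (excess BnBr, K2CO3, DMF, 60 °C) would give 2,4,6-tris(benzyloxy)benzaldehyde F8. MgBr2·OEt2 (toluene/Et2O, reflux) would then remove one benzyl group ortho to the formyl group by chelation-controlled cleavage and give 9.

## Further compounds

F1 | step 12 | perbenzylated trimer with free C8, [penta-O-benzylepicatechin]-(4β→8)-[penta-O-benzylepicatechin]-(4β→8)-[penta-O-benzylepicatechin] | c3ccccc3COc1cc(OCc3ccccc3)c2c(c1)O[C@H](c1ccc(OCc3ccccc3)c(OCc3ccccc3)c1)[C@H](OCc3ccccc3)[C@H]2c1c(OCc3ccccc3)cc(OCc3ccccc3)c2c1O[C@H](c1ccc(OCc3ccccc3)c(OCc3ccccc3)c1)[C@H](OCc3ccccc3)[C@H]2c1c(OCc3ccccc3)cc(OCc3ccccc3)c2c1O[C@H](c1ccc(OCc3ccccc3)c(OCc3ccccc3)c1)[C@H](OCc3ccccc3)C2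
F2 | step 12 | 8-bromo perbenzylated tetramer (eicosa-O-benzyl-8-bromocinnamtannin A2) | Brc1c(OCc3ccccc3)cc(OCc3ccccc3)c2c1O[C@H](c1ccc(OCc3ccccc3)c(OCc3ccccc3)c1)[C@H](OCc3ccccc3)[C@H]2c1c(OCc3ccccc3)cc(OCc3ccccc3)c2c1O[C@H](c1ccc(OCc3ccccc3)c(OCc3ccccc3)c1)[C@H](OCc3ccccc3)[C@H]2c1c(OCc3ccccc3)cc(OCc3ccccc3)c2c1O[C@H](c1ccc(OCc3ccccc3)c(OCc3ccccc3)c1)[C@H](OCc3ccccc3)[C@H]2c1c(OCc3ccccc3)cc(OCc3ccccc3)c2c1O[C@H](c1ccc(OCc3ccccc3)c(OCc3ccccc3)c1)[C@H](OCc3ccccc3)C2
F3 | step 9 | perbenzylated trimer-8-carbaldehyde | O=Cc1c(OCc3ccccc3)cc(OCc3ccccc3)c2c1O[C@H](c1ccc(OCc3ccccc3)c(OCc3ccccc3)c1)[C@H](OCc3ccccc3)[C@H]2c1c(OCc3ccccc3)cc(OCc3ccccc3)c2c1O[C@H](c1ccc(OCc3ccccc3)c(OCc3ccccc3)c1)[C@H](OCc3ccccc3)[C@H]2c1c(OCc3ccccc3)cc(OCc3ccccc3)c2c1O[C@H](c1ccc(OCc3ccccc3)c(OCc3ccccc3)c1)[C@H](OCc3ccccc3)C2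
F4 | step 9 | 3,5-bis(benzyloxy)phenyl N,N-diethylcarbamate | CCN(CC)C(=O)Oc1cc(OCc2ccccc2)cc(OCc2ccccc2)c1
F5 | step 9 | [2-(diethylcarbamoyloxy)-4,6-bis(benzyloxy)phenyl](perbenzylated trimer-8-yl)methanol, either carbinol epimer | CCN(CC)C(=O)Oc1cc(OCc3ccccc3)cc(OCc3ccccc3)c1C(O)c1c(OCc3ccccc3)cc(OCc3ccccc3)c2c1O[C@H](c1ccc(OCc3ccccc3)c(OCc3ccccc3)c1)[C@H](OCc3ccccc3)[C@H]2c1c(OCc3ccccc3)cc(OCc3ccccc3)c2c1O[C@H](c1ccc(OCc3ccccc3)c(OCc3ccccc3)c1)[C@H](OCc3ccccc3)[C@H]2c1c(OCc3ccccc3)cc(OCc3ccccc3)c2c1O[C@H](c1ccc(OCc3ccccc3)c(OCc3ccccc3)c1)[C@H](OCc3ccccc3)C2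
F6 | step 6 | 4β-(2,6-dimethylphenylthio)-3,5,7,3′,4′-penta-O-benzylepicatechin | c3ccccc3COc1cc(OCc3ccccc3)c2c(c1)O[C@H](c1ccc(OCc3ccccc3)c(OCc3ccccc3)c1)[C@H](OCc3ccccc3)[C@H]2Sc1c(C)cccc1C
F7 | step 6 | 8-bromo perbenzylated dimer carrying a 4β-(2,6-dimethylphenylthio) group on its lower unit | Brc1c(OCc3ccccc3)cc(OCc3ccccc3)c2c1O[C@H](c1ccc(OCc3ccccc3)c(OCc3ccccc3)c1)[C@H](OCc3ccccc3)[C@H]2c1c(OCc3ccccc3)cc(OCc3ccccc3)c2c1O[C@H](c1ccc(OCc3ccccc3)c(OCc3ccccc3)c1)[C@H](OCc3ccccc3)[C@H]2Sc1c(C)cccc1C
F8 | step 7 | 2,4,6-tris(benzyloxy)benzaldehyde | O=Cc1c(OCc2ccccc2)cc(OCc2ccccc2)cc1OCc1ccccc1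
A1 | alternative 1 | 4β-(triisopropylsilyloxyethynyl)-3,5,7,3′,4′-penta-O-benzylepicatechin | c3ccccc3COc1cc(OCc3ccccc3)c2c(c1)O[C@H](c1ccc(OCc3ccccc3)c(OCc3ccccc3)c1)[C@H](OCc3ccccc3)[C@H]2C#CO[Si](C(C)C)(C(C)C)C(C)C
A2 | alternative 1 | 3-benzyloxy-4-[(Z)-3-(3,4-bis(benzyloxy)phenyl)prop-2-enyl]cyclobut-2-enone | O=C1C=C(OCc2ccccc2)C1C/C=C\c1ccc(OCc2ccccc2)c(OCc2ccccc2)c1
A3 | alternative 1 | unit 1 joined 4β to C8 of a new ring A with free C8a hydroxyl, C7 triisopropylsilyloxy, C5 benzyloxy and a (Z)-cinnamyl chain at C4a | c3ccccc3COc1cc(OCc3ccccc3)c2c(c1)O[C@H](c1ccc(OCc3ccccc3)c(OCc3ccccc3)c1)[C@H](OCc3ccccc3)[C@H]2c1c(O[Si](C(C)C)(C(C)C)C(C)C)cc(OCc3ccccc3)c(C/C=C\c4ccc(OCc3ccccc3)c(OCc3ccccc3)c4)c1O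
A4 | alternative 2 | methyl 3,5,7-trioxooctanoate carrying the benzyl-protected units 1 to 3 (4β of unit 3) at C2 | c3ccccc3COc1cc(OCc3ccccc3)c2c(c1)O[C@H](c1ccc(OCc3ccccc3)c(OCc3ccccc3)c1)[C@H](OCc3ccccc3)[C@H]2c1c(OCc3ccccc3)cc(OCc3ccccc3)c2c1O[C@H](c1ccc(OCc3ccccc3)c(OCc3ccccc3)c1)[C@H](OCc3ccccc3)[C@H]2c1c(OCc3ccccc3)cc(OCc3ccccc3)c2c1O[C@H](c1ccc(OCc3ccccc3)c(OCc3ccccc3)c1)[C@H](OCc3ccccc3)[C@H]2C(C(=O)OC)C(=O)CC(=O)CC(C)=O
A5 | alternative 2 | benzyl-protected units 1 to 3 joined 4β to C3 of 2,4,6-trihydroxyacetophenone | c3ccccc3COc1cc(OCc3ccccc3)c2c(c1)O[C@H](c1ccc(OCc3ccccc3)c(OCc3ccccc3)c1)[C@H](OCc3ccccc3)[C@H]2c1c(OCc3ccccc3)cc(OCc3ccccc3)c2c1O[C@H](c1ccc(OCc3ccccc3)c(OCc3ccccc3)c1)[C@H](OCc3ccccc3)[C@H]2c1c(OCc3ccccc3)cc(OCc3ccccc3)c2c1O[C@H](c1ccc(OCc3ccccc3)c(OCc3ccccc3)c1)[C@H](OCc3ccccc3)[C@H]2c1c(O)cc(O)c(C(C)=O)c1O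
A6 | alternative 3 | 3,5-bis(benzyloxy)-2-[1-(perbenzylated trimer-8-yl)prop-2-enyl]phenyl 3,4-bis(benzyloxy)benzoate | C=C[C@H](c1c(OC(=O)c4ccc(OCc3ccccc3)c(OCc3ccccc3)c4)cc(OCc3ccccc3)cc1OCc3ccccc3)c1c(OCc3ccccc3)cc(OCc3ccccc3)c2c1O[C@H](c1ccc(OCc3ccccc3)c(OCc3ccccc3)c1)[C@H](OCc3ccccc3)[C@H]2c1c(OCc3ccccc3)cc(OCc3ccccc3)c2c1O[C@H](c1ccc(OCc3ccccc3)c(OCc3ccccc3)c1)[C@H](OCc3ccccc3)[C@H]2c1c(OCc3ccccc3)cc(OCc3ccccc3)c2c1O[C@H](c1ccc(OCc3ccccc3)c(OCc3ccccc3)c1)[C@H](OCc3ccccc3)C2
A7 | alternative 3 | benzyl-protected tetramer with unit 1 as a 4-aryl-flav-2-ene | c3ccccc3COc1cc(OCc3ccccc3)c2c(c1)OC(c1ccc(OCc3ccccc3)c(OCc3ccccc3)c1)=C[C@H]2c1c(OCc3ccccc3)cc(OCc3ccccc3)c2c1O[C@H](c1ccc(OCc3ccccc3)c(OCc3ccccc3)c1)[C@H](OCc3ccccc3)[C@H]2c1c(OCc3ccccc3)cc(OCc3ccccc3)c2c1O[C@H](c1ccc(OCc3ccccc3)c(OCc3ccccc3)c1)[C@H](OCc3ccccc3)[C@H]2c1c(OCc3ccccc3)cc(OCc3ccccc3)c2c1O[C@H](c1ccc(OCc3ccccc3)c(OCc3ccccc3)c1)[C@H](OCc3ccccc3)C2
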